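**Strategy.** The isoindolinone (rings A and B) is joined last to the dienone ring C by a catalytic asymmetric Mannich reaction, so everything rests on ring C (C1 carbonyl, C3 oxygen, C4–H, C5 methyl, quaternary C6 with both prenyl groups). Because C6 cannot aromatize and C1/C3 carry oxygen 1,3 to each other, ring C is the 6π-electrocyclization product of a dienylketene. One operation, Pd-catalysed coupling of a 4-chloro-3-ethoxycyclobutenone with a tetrasubstituted alkenylstannane followed by 4π opening and 6π closure, forges C4–C5 and then C1–C6. The precursors are a four-membered ring and an acyclic diprenyl vinylstannane.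

Key step: step 5

Remark: ring C is numbered C1 (C=O), C2 (lactam-bearing carbon), C3 (C–O), C4 (CH), C5 (C–CH3), C6 (diprenyl carbon); the four-membered ring of 4 and 10 carries the same numbers C1 to C4, and the hydroxy-dienone drawn for 13 and 18 stands for all tautomers of the 1,3-dione.

Step 1
Reactants: 1 ethoxyacetylene; 2 chloroacetyl chloride
Product: 4 4-chloro-3-ethoxycyclobut-2-en-1-one (racemic), via chloroketene 3 (not isolated)
Conditions: Et3N (slow addition), Et2O, 0 °C → rt
Reagents that add atoms: none
Why: In situ ketene–ynol ether [2+2] cycloaddition in which the nucleophilic terminal carbon of 1 attacks the ketene carbonyl carbon, so the ethoxy group ends up at C3 and the chlorine at C4, whose racemic centre is destroyed in step 5.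

Step 2
Reactants: 5 6-methylhept-5-en-2-one
Product: 6 6-methyl-3-methylidenehept-5-en-2-one
Conditions: paraformaldehyde, N-methylanilinium trifluoroacetate, THF, reflux
Reagents that add atoms: formaldehyde (as paraformaldehyde), C=O
Why: Ammonium-salt-mediated Mannich-type α-methylenation proceeds through the more substituted enol of the methyl ketone, so the methylene group should enter at C3 and not at C1.

Step 3
Reactants: 6 6-methyl-3-methylidenehept-5-en-2-one
Product: 8 6-methyl-3-(3-methylbut-2-en-1-yl)hepta-2,5-dien-2-yl trifluoromethanesulfonate, via bromomagnesium enolate 7 (not isolated)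
Conditions: (2-methylprop-1-en-1-yl)magnesium bromide, CuBr·SMe2 (10 mol%), THF, −78 → −30 °C; then 2-[N,N-bis(trifluoromethylsulfonyl)amino]-5-chloropyridine, −78 °C → rt
Reagents that add atoms: (2-methylprop-1-en-1-yl)magnesium bromide, CC(C)=C[Mg]Br; 2-[N,N-bis(trifluoromethylsulfonyl)amino]-5-chloropyridine, FC(F)(F)S(=O)(=O)N(c1ccc(Cl)cn1)S(=O)(=O)C(F)(F)F
Why: Copper-catalysed conjugate addition of the alkenyl Grignard reagent gives the tetrasubstituted enolate regiospecifically and O-sulfonylation traps it as the enol triflate, which has no E/Z isomers because both groups on the distal carbon are now prenyl.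

Step 4
Reactants: 8 6-methyl-3-(3-methylbut-2-en-1-yl)hepta-2,5-dien-2-yl trifluoromethanesulfonate
Product: 9 trimethyl[6-methyl-3-(3-methylbut-2-en-1-yl)hepta-2,5-dien-2-yl]stannane
Conditions: Me3SnSnMe3, Pd(PPh3)4 (5 mol%), LiCl, 1,4-dioxane, 90 °C
Reagents that add atoms: hexamethylditin, C[Sn](C)(C)[Sn](C)(C)C
Why: Pd-catalysed stannylation of an enol triflate with a distannane (oxidative addition, Sn–Sn transmetalation, reductive elimination), in which LiCl stabilises the alkenylpalladium species and the small Me3Sn group tolerates the tetrasubstituted carbon.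

Step 5
Reactants: 4 4-chloro-3-ethoxycyclobut-2-en-1-one; 9 trimethyl[6-methyl-3-(3-methylbut-2-en-1-yl)hepta-2,5-dien-2-yl]stannane
Product: 12 3-ethoxy-5-methyl-6,6-bis(3-methylbut-2-en-1-yl)cyclohexa-2,4-dien-1-one, via 4-alkenylcyclobutenone 10 (not isolated), via dienylketene 11 (not isolated)
Conditions: (PhCN)2PdCl2 (5 mol%), tri(2-furyl)phosphine (10 mol%), CuI (10 mol%), 1,4-dioxane, 50 °C, then 100 °C
Reagents that add atoms: none
Why: Zerovalent palladium inserts into the allylic, α-keto C4–Cl bond of 4, the alkenyl group of 9 is transferred from tin (CuI assisting the hindered transmetalation) and reductive elimination gives 10 with the new C4–C5 bond, after which 10 opens at 100 °C by 4π-conrotatory cleavage of its C1–C4 bond to dienylketene 11, whose ketene carbon closes onto the diprenyl-substituted alkene terminus to form C1–C6. The closest known reaction type is the Stille coupling/thermal benzannulation of 4-chlorocyclobutenones with alkenylstannanes, which normally ends in a phenol. The six-membered ring C is closed by a thermal 6π-disrotatory electrocyclization of the dienylketene. No stereocentre is formed, since C6 carries two identical prenyl groups and the racemic centre of 4 and 10 becomes sp2. The coupling has no regiochemical issue because the oxyallyl palladium unit derived from 4 has two equivalent CH termini, and although only the ketene isomer with the alkenyl group turned inward can cyclize, reversible ring opening should funnel 10 through it. Tautomerization to a phenol is blocked by the quaternary C6, so the dienone is the end point, provided that 6π closure outruns a 1,7-hydrogen shift in 11 and Cope rearrangement of a prenyl group in 12.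

Step 6
Reactants: 12 3-ethoxy-5-methyl-6,6-bis(3-methylbut-2-en-1-yl)cyclohexa-2,4-dien-1-one
Product: 13 3-hydroxy-5-methyl-6,6-bis(3-methylbut-2-en-1-yl)cyclohexa-2,4-dien-1-one
Conditions: 1 M HCl, THF, 0 °C → rt
Reagents that add atoms: water, O
Why: Acid hydrolysis of a vinylogous ester (C-protonation, addition of water to the oxocarbenium ion, loss of ethanol) should be fast under conditions too mild to hydrate the prenyl groups or cyclize them onto the enol.

Step 7
Reactants: 14 2-bromo-6-methoxybenzaldehyde
Product: 15 methyl 2-formyl-3-methoxybenzoate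
Conditions: Pd(OAc)2 (3 mol%), Xantphos (6 mol%), CO (1 atm), Et3N, MeOH/DMF, 70 °C
Reagents that add atoms: carbon monoxide, [C-]#[O+]; methanol, CO
Why: Pd-catalysed alkoxycarbonylation of the aryl bromide (oxidative addition, CO insertion, methanolysis of the acylpalladium species) tolerates the ortho aldehyde and places the carboxyl carbon next to the formyl group without any regiochemical question.

Step 8
Reactants: 15 methyl 2-formyl-3-methoxybenzoate
Product: 16 3-hydroxy-4-methoxy-2,3-dihydro-1H-isoindol-1-one (racemic)
Conditions: NH3 (7 M in MeOH), rt; aqueous work-up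
Reagents that add atoms: ammonia, N
Why: Ammonia adds to the aldehyde and the carbinolamine nitrogen closes onto the neighbouring ester (5-exo-trig lactamization), giving the racemic hydroxylactam whose stereocentre is erased in the next step.

Step 9
Reactants: 13 3-hydroxy-5-methyl-6,6-bis(3-methylbut-2-en-1-yl)cyclohexa-2,4-dien-1-one; 16 3-hydroxy-4-methoxy-2,3-dihydro-1H-isoindol-1-one
Product: 18 (3R)-3-[2-hydroxy-4-methyl-5,5-bis(3-methylbut-2-en-1-yl)-6-oxocyclohexa-1,3-dien-1-yl]-4-methoxy-2,3-dihydro-1H-isoindol-1-one (target CNP0508988.2), via N-acylimine 17 (not isolated)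
Conditions: TRIP [3,3'-bis(2,4,6-triisopropylphenyl)-1,1'-binaphthyl-2,2'-diyl hydrogen phosphate] (10 mol%) of the handedness that delivers (3R)-18, 4 Å MS, CH2Cl2, −20 °C → rt
Reagents that add atoms: none
Why: Chiral phosphoric acid-catalysed N-acyliminium Mannich reaction in which the acid dehydrates 16 to the N-acylimine and holds it and the enol of 13 in one hydrogen-bonded ion pair, so that C2 of the enol attacks one face of the imine carbon and sets the only stereocentre, the sense of induction having to be confirmed.

**Compound list**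

1 | ethoxyacetylene | C#COCC | starting material
2 | chloroacetyl chloride | ClCC(Cl)=O | starting material
3 | chloroketene | ClC=C=O | intermediate
4 | 4-chloro-3-ethoxycyclobut-2-en-1-one (racemic) | CCOC1=CC(=O)C1Cl | intermediate
5 | 6-methylhept-5-en-2-one | CC(=O)CCC=C(C)C | starting material
6 | 6-methyl-3-methylidenehept-5-en-2-one | CC(=O)C(=C)CC=C(C)C | intermediate
7 | bromomagnesium 6-methyl-3-(3-methylbut-2-en-1-yl)hepta-2,5-dien-2-olate | CC(O[Mg]Br)=C(CC=C(C)C)CC=C(C)C | intermediate
8 | 6-methyl-3-(3-methylbut-2-en-1-yl)hepta-2,5-dien-2-yl trifluoromethanesulfonate | CC(OS(=O)(=O)C(F)(F)F)=C(CC=C(C)C)CC=C(C)C | intermediate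
9 | trimethyl[6-methyl-3-(3-methylbut-2-en-1-yl)hepta-2,5-dien-2-yl]stannane | C[Sn](C)(C)C(C)=C(CC=C(C)C)CC=C(C)C | intermediate
10 | 3-ethoxy-4-[6-methyl-3-(3-methylbut-2-en-1-yl)hepta-2,5-dien-2-yl]cyclobut-2-en-1-one (racemic) | CCOC1=CC(=O)C1C(C)=C(CC=C(C)C)CC=C(C)C | intermediate
11 | (3E)-3-ethoxy-5,9-dimethyl-6-(3-methylbut-2-en-1-yl)deca-1,3,5,8-tetraen-1-one (dienylketene) | CCO/C(C=C=O)=C/C(C)=C(CC=C(C)C)CC=C(C)C | intermediate
12 | 3-ethoxy-5-methyl-6,6-bis(3-methylbut-2-en-1-yl)cyclohexa-2,4-dien-1-one | CCOC1=CC(=O)C(CC=C(C)C)(CC=C(C)C)C(C)=C1 | intermediate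
13 | 3-hydroxy-5-methyl-6,6-bis(3-methylbut-2-en-1-yl)cyclohexa-2,4-dien-1-one | OC1=CC(=O)C(CC=C(C)C)(CC=C(C)C)C(C)=C1 | intermediate
14 | 2-bromo-6-methoxybenzaldehyde | COc1cccc(Br)c1C=O | starting material
15 | methyl 2-formyl-3-methoxybenzoate | COC(=O)c1cccc(OC)c1C=O | intermediate
16 | 3-hydroxy-4-methoxy-2,3-dihydro-1H-isoindol-1-one (racemic) | COc1cccc2c1C(O)NC2=O | intermediate
17 | 4-methoxy-1H-isoindol-1-one (N-acylimine) | COc1cccc2c1C=NC2=O | intermediate
18 | (3R)-3-[2-hydroxy-4-methyl-5,5-bis(3-methylbut-2-en-1-yl)-6-oxocyclohexa-1,3-dien-1-yl]-4-methoxy-2,3-dihydro-1H-isoindol-1-one | COc1cccc2c1[C@H](C1=C(O)C=C(C)C(CC=C(C)C)(CC=C(C)C)C1=O)NC2=O | target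

**Totals.** Total step count: 9. Longest linear sequence: 6 steps (5 → 6 → 8 → 9 → 12 → 13 → 18; steps 2, 3, 4, 5, 6 and 9).

**Steps most likely to fail**

Step 5. Transfer of the tetrasubstituted alkenyl group from tin to palladium may be too slow, so that methyl transfer, protodestannylation or decomposition of 4 take over, and prolonged heating may trigger Cope rearrangement of the product. The fallback gives up the four-membered ring and builds ring C by an acylation–aldol sequence that makes the same two ring bonds in two operations. It sets out from 6: enolate 7 is generated as in step 3 and C-acylated at −78 °C with diketene (4-methylideneoxetan-2-one), which forms C6–C1 and should give 3,3-bis(3-methylbut-2-en-1-yl)heptane-2,4,6-trione F1. LiN(iPr)2 (2.2 equiv, THF, −78 → 0 °C) then forms the dianion of the 1,3-diketone unit, whose terminal carbanion adds to the acetyl group next to the quaternary carbon (C4–C5) to give the aldol 5-hydroxy-5-methyl-4,4-bis(3-methylbut-2-en-1-yl)cyclohexane-1,3-dione F2. Acid work-up dehydrates it to 13, where the route is rejoined.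

Step 9. Facial selectivity may be low, and the acid may erode the enantiomeric purity through reversible retro-Mannich cleavage. The fallback uses an acyclic imine under bifunctional hydrogen-bond catalysis and closes the lactam afterwards. It sets out from 15, which with tert-butyl carbamate, PhSO2Na and HCO2H in aqueous MeOH should give the amido sulfone tert-butyl N-[(benzenesulfonyl)(2-methoxy-6-(methoxycarbonyl)phenyl)methyl]carbamate F3. In toluene with aqueous K2CO3 this releases the N-Boc imine methyl 2-[(E)-(tert-butoxycarbonylimino)methyl]-3-methoxybenzoate F4 in situ, to which 13 adds under a quinine- or quinidine-derived squaramide (the catalyst being selected for the (R) centre) to give methyl 2-[(R)-(tert-butoxycarbonylamino)(2-hydroxy-4-methyl-5,5-bis(3-methylbut-2-en-1-yl)-6-oxocyclohexa-1,3-dien-1-yl)methyl]-3-methoxybenzoate F5. TMSOTf/2,6-lutidine followed by MeOH removes the Boc group without strong acid to give the amino ester methyl 2-[(R)-amino(2-hydroxy-4-methyl-5,5-bis(3-methylbut-2-en-1-yl)-6-oxocyclohexa-1,3-dien-1-yl)methyl]-3-methoxybenzoate F6. This is not isolated and lactamizes onto the ester with Et3N to give 18, where the route ends.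

Step 1. Chloroketene may oligomerize, or the acid chloride may acylate the ynol ether, faster than the cycloaddition takes place. The fallback uses the more electrophilic dichloroketene and removes one chlorine afterwards. It sets out from 1: dichloroketene generated from trichloroacetyl chloride and Zn(Cu) in Et2O/DME should give 4,4-dichloro-3-ethoxycyclobut-2-en-1-one F7. One equivalent of Zn dust in AcOH/TMEDA/EtOH at 0 °C then removes a single chlorine to give 4, where the route is rejoined.

**Further compounds**

F1 | step 5 | 3,3-bis(3-methylbut-2-en-1-yl)heptane-2,4,6-trione | CC(=O)C(CC=C(C)C)(CC=C(C)C)C(=O)CC(C)=O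
F2 | step 5 | 5-hydroxy-5-methyl-4,4-bis(3-methylbut-2-en-1-yl)cyclohexane-1,3-dione (racemic) | CC1(O)CC(=O)CC(=O)C1(CC=C(C)C)CC=C(C)C
F3 | step 9 | tert-butyl N-[(benzenesulfonyl)(2-methoxy-6-(methoxycarbonyl)phenyl)methyl]carbamate (racemic) | COC(=O)c1cccc(OC)c1C(NC(=O)OC(C)(C)C)S(=O)(=O)c1ccccc1
F4 | step 9 | methyl 2-[(E)-(tert-butoxycarbonylimino)methyl]-3-methoxybenzoate | COC(=O)c1cccc(OC)c1/C=N/C(=O)OC(C)(C)C
F5 | step 9 | methyl 2-[(R)-(tert-butoxycarbonylamino)(2-hydroxy-4-methyl-5,5-bis(3-methylbut-2-en-1-yl)-6-oxocyclohexa-1,3-dien-1-yl)methyl]-3-methoxybenzoate | COC(=O)c1cccc(OC)c1[C@H](C1=C(O)C=C(C)C(CC=C(C)C)(CC=C(C)C)C1=O)NC(=O)OC(C)(C)C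
F6 | step 9 | methyl 2-[(R)-amino(2-hydroxy-4-methyl-5,5-bis(3-methylbut-2-en-1-yl)-6-oxocyclohexa-1,3-dien-1-yl)methyl]-3-methoxybenzoate | COC(=O)c1cccc(OC)c1[C@H](C1=C(O)C=C(C)C(CC=C(C)C)(CC=C(C)C)C1=O)N
F7 | step 1 | 4,4-dichloro-3-ethoxycyclobut-2-en-1-one | CCOC1=CC(=O)C1(Cl)Cl
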